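**Retrosynthetic overview**
1. Target 17 ⇐ diol 16 (acetylation of the primary OH) ⇐ mixed methyl ketal 15, in which the cyclopentenone C=O is tied to the CH2O arm (mild hydrolysis).
2. 15 ⇐ methyl ketone 11 + ylide from 5-bromo-2-methylpent-2-ene (Z-selective Wittig builds the side chain while the ketal masks the enone).
3. Key disconnection C2–C1′ (ring-to-ring bond): 11 ⇐ bromo ketal 10 by a tethered 6-exo radical cyclisation onto an acetylcyclopentene, ended by H-atom transfer (sets C2, C3 and C1′ in one step).
4. 10 ⇐ enone diol 6 + methyl dienol ether of (4S)-4-methylcyclopent-2-en-1-one (NBS bromo-ketalisation); 6 ⇐ 3-methylcyclohex-2-en-1-one.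
5. Ring order: cyclopentenone ring bought (7); cyclopentane ring by ozonolysis/aldol ring contraction (step 3); temporary oxane (ketal) ring made in step 6 and opened in step 9.

Locants (target name): cyclopentane C1 (C–OH, CH2OAc), C2 (bears the cyclopentenone), C3 (bears the side chain); cyclopentenone C1′ (ring junction), C2′ (C=O), C5′ (CH–CH3). Target = 1R,2S,3R,1′S,5′R: CH2OAc, cyclopentenone and side chain all cis on the cyclopentane (OH trans); CH3 and cyclopentyl cis on the cyclopentenone.
Assumption 1: (4S)-4-methylcyclopent-2-en-1-one (7) is bought as the single enantiomer.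
Assumption 2: the lipase in step 2 is chosen to acylate the (S)-diol faster, so the (R)-diol is recovered.

**Step 1**
Reactants: 1 3-methylcyclohex-2-en-1-one
Product: 3 rac-1-(hydroxymethyl)-3-methylcyclohex-2-en-1-ol, via silylmethyl carbinol 2 (not isolated)
Conditions: (i-PrO)Me2SiCH2MgCl, THF, 0 °C; then KF, KHCO3, 30% H2O2, MeOH/THF, rt
Reagents that add atoms: (isopropoxydimethylsilyl)methylmagnesium chloride, CC(C)O[Si](C)(C)C[Mg]Cl; hydrogen peroxide, OO
Why: Tamao–Kumada nucleophilic hydroxymethylation (1,2-Grignard addition to the β,β-disubstituted enone, then Tamao oxidation of the C–Si bond) gives the racemic tertiary allylic 1,2-diol under non-acidic conditions.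

**Step 2**
Reactants: 3 rac-1-(hydroxymethyl)-3-methylcyclohex-2-en-1-ol
Product: 4 (1R)-1-(hydroxymethyl)-3-methylcyclohex-2-en-1-ol
Conditions: a lipase (taken from a screening panel) that leaves the (R)-diol, vinyl acetate, t-BuOMe, 25 °C, stopped at about 55% conversion
Reagents that add atoms: none
Why: Enzymatic kinetic resolution by acylation of the primary OH leaves the slow-reacting enantiomer, fixing the quaternary carbinol centre (C1 of the target) as R.

**Step 3**
Reactants: 4 (1R)-1-(hydroxymethyl)-3-methylcyclohex-2-en-1-ol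
Product: 6 1-[(3R)-3-hydroxy-3-(hydroxymethyl)cyclopent-1-en-1-yl]ethan-1-one, via keto aldehyde 5 (not isolated)
Conditions: O3, CH2Cl2/MeOH, −78 °C; Me2S; then piperidine/AcOH (cat.), PhH, 50 °C
Reagents that add atoms: ozone, [O-][O+]=O
Why: Ozonolysis of the ring alkene followed by intramolecular aldol condensation (methylene of the methyl ketone onto the aldehyde) contracts the ring to the 1-acetylcyclopentene, and the carbinol centre has no α-H so it cannot epimerise.

**Step 4**
Reactants: 7 (4S)-4-methylcyclopent-2-en-1-one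
Product: 8 (5S)-3,3-dimethoxy-5-methylcyclopent-1-ene
Conditions: MeOSiMe3 (2.5 equiv), Me3SiOTf (5 mol%), CH2Cl2, −78 °C; pyridine quench
Reagents that add atoms: methoxytrimethylsilane, CO[Si](C)(C)C
Why: Noyori ketalisation converts the enone into its dimethyl ketal at low temperature without moving the double bond or touching the methyl-bearing stereocentre.

**Step 5**
Reactants: 8 (5S)-3,3-dimethoxy-5-methylcyclopent-1-ene; 6 1-[(3R)-3-hydroxy-3-(hydroxymethyl)cyclopent-1-en-1-yl]ethan-1-one
Product: 10 1-[(3R)-3-({[(1S,4R,5S)-5-bromo-1-methoxy-4-methylcyclopent-2-en-1-yl]oxy}methyl)-3-hydroxycyclopent-1-en-1-yl]ethan-1-one, via methoxy diene 9 (not isolated)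
Conditions: Me3SiOTf, i-Pr2NEt, CH2Cl2, −40 °C; cold NaHCO3 wash; then 6, NBS, 2,6-lutidine, CH2Cl2, −78 °C
Reagents that add atoms: N-bromosuccinimide, O=C1CCC(=O)N1Br
Why: Gassman-type loss of MeOH gives the cross-conjugated methyl dienol ether, and NBS bromo-etherification with the primary OH of 6 (Ueno–Stork haloacetal formation) puts Br on C1′ anti to the neighbouring CH3 and the alkoxy group on C2′ anti to Br, so the OCH2 tether and CH3 end cis.

**Step 6**
Reactants: 10 the bromo ketal
Product: 11 tricyclic ketal methyl ketone: C2 of the (now saturated) cyclopentane bonded to C1′; C2′ a methyl ketal closed onto the C1–CH2O arm (ring O–CH2–C1–C2–C1′–C2′); acetyl on C3; configuration 1R,2S,3R,1′S,2′S,5′R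
Conditions: Bu3SnH (1.3 equiv, syringe pump), AIBN (0.2 equiv), PhH (5 mM), 80 °C
Reagents that add atoms: none
Why: Ueno–Stork 6-exo-trig radical cyclisation (Giese-type addition of the nucleophilic β-alkoxyalkyl radical to the enone) is forced by the tether to form C2–C1′ on the CH2O face of the cyclopentane and cis to the ketal oxygen, hence cis to CH3, on the cyclopentene (the cyclopentene sits exo), and Bu3SnH then delivers H to the α-keto radical at C3 from the open convex face, leaving the acetyl cis to C1′.

**Step 7**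
Reactants: 12 5-bromo-2-methylpent-2-ene
Product: 13 (4-methylpent-3-en-1-yl)triphenylphosphonium bromide
Conditions: PPh3, MeCN, reflux
Reagents that add atoms: triphenylphosphine, c1ccc(cc1)P(c1ccccc1)c1ccccc1
Why: SN2 quaternisation of triphenylphosphine by the primary bromide gives the Wittig salt.

**Step 8**
Reactants: 13 (4-methylpent-3-en-1-yl)triphenylphosphonium bromide; 11 tricyclic ketal methyl ketone
Product: 15 tricyclic ketal of 11 with the acetyl replaced by the (2Z)-6-methylhepta-2,5-dien-2-yl group, via phosphorus ylide 14 (not isolated)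
Conditions: 13 (3 equiv), NaN(SiMe3)2 (3 equiv), THF, 0 °C; then 11, −78 °C → rt
Reagents that add atoms: none
Why: Salt-free Wittig olefination of an α-branched methyl ketone with a non-stabilised ylide favours the alkene with the ring carbon and the chain CH2 cis (Z), and because the ketal masks the cyclopentenone carbonyl and C1′ has no acidic H only the acetyl reacts.

**Step 9**
Reactants: 15 tricyclic ketal with Z side chain
Product: 16 (4R,5S)-5-[(1S,2R,5R)-2-hydroxy-2-(hydroxymethyl)-5-[(2Z)-6-methylhepta-2,5-dien-2-yl]cyclopentyl]-4-methylcyclopent-2-en-1-one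
Conditions: PPTS (0.2 equiv), acetone/H2O 10:1, 0 °C → rt
Reagents that add atoms: water, O
Why: Mild acid hydrolysis of the allylic mixed ketal releases the cyclopentenone and the primary alcohol without base, so the kinetically set cis C1′/C5′ relationship α to the new ketone is kept.

**Step 10**
Reactants: 16 the diol ketone
Product: 17 [(1R,2S,3R)-1-hydroxy-2-[(1S,5R)-5-methyl-2-oxocyclopent-3-en-1-yl]-3-[(2Z)-6-methylhepta-2,5-dien-2-yl]cyclopentyl]methyl acetate (target)
Conditions: Ac2O (1.2 equiv), pyridine, CH2Cl2, 0 °C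
Reagents that add atoms: acetic anhydride, CC(=O)OC(C)=O
Why: Selective acetylation of the primary over the tertiary alcohol under cold, weakly basic conditions that do not enolise C1′.

**Compound list**
1 | 3-methylcyclohex-2-en-1-one | CC1=CC(=O)CCC1 | starting material
2 | rac-1-{[dimethyl(propan-2-yloxy)silyl]methyl}-3-methylcyclohex-2-en-1-ol | CC(C)O[Si](C)(C)CC1(O)CCCC(C)=C1 | intermediate
3 | rac-1-(hydroxymethyl)-3-methylcyclohex-2-en-1-ol | OCC1(O)CCCC(C)=C1 | intermediate
4 | (1R)-1-(hydroxymethyl)-3-methylcyclohex-2-en-1-ol | OC[C@@]1(O)CCCC(C)=C1 | intermediate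
5 | (2S)-2-hydroxy-2-(hydroxymethyl)-6-oxoheptanal | OC[C@@](C=O)(O)CCCC(C)=O | intermediate
6 | 1-[(3R)-3-hydroxy-3-(hydroxymethyl)cyclopent-1-en-1-yl]ethan-1-one | OC[C@@]1(O)CCC(C(C)=O)=C1 | intermediate
7 | (4S)-4-methylcyclopent-2-en-1-one | C[C@@H]1C=CC(=O)C1 | starting material
8 | (5S)-3,3-dimethoxy-5-methylcyclopent-1-ene | C[C@@H]1C=CC(OC)(OC)C1 | intermediate
9 | (5R)-2-methoxy-5-methylcyclopenta-1,3-diene | COC1=C[C@H](C)C=C1 | intermediate
10 | 1-[(3R)-3-({[(1S,4R,5S)-5-bromo-1-methoxy-4-methylcyclopent-2-en-1-yl]oxy}methyl)-3-hydroxycyclopent-1-en-1-yl]ethan-1-one | O(C[C@@]1(O)CCC(C(C)=O)=C1)[C@@]2(OC)C=C[C@@H](C)[C@@H]2Br | intermediate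
11 | tricyclic ketal methyl ketone (1R,2S,3R,1′S,2′S,5′R; acetyl, C1′ and CH2O cis on the cyclopentane; C2, ketal O–CH2 and CH3 cis on the cyclopentene) | O1C[C@@]2(O)CC[C@@H](C(C)=O)[C@H]2[C@H]3[C@]1(OC)C=C[C@H]3C | intermediate
12 | 5-bromo-2-methylpent-2-ene | CC(C)=CCCBr | starting material
13 | (4-methylpent-3-en-1-yl)triphenylphosphonium bromide | CC(C)=CCC[P+](c1ccccc1)(c1ccccc1)c1ccccc1.[Br-] | intermediate
14 | (4-methylpent-3-en-1-ylidene)triphenylphosphorane | CC(C)=CCC=P(c1ccccc1)(c1ccccc1)c1ccccc1 | intermediate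
15 | tricyclic ketal as 11 with (2Z)-6-methylhepta-2,5-dien-2-yl on C3 in place of acetyl | O1C[C@@]2(O)CC[C@@H](/C(C)=C\CC=C(C)C)[C@H]2[C@H]3[C@]1(OC)C=C[C@H]3C | intermediate
16 | (4R,5S)-5-[(1S,2R,5R)-2-hydroxy-2-(hydroxymethyl)-5-[(2Z)-6-methylhepta-2,5-dien-2-yl]cyclopentyl]-4-methylcyclopent-2-en-1-one | OC[C@@]1(O)CC[C@@H](/C(C)=C\CC=C(C)C)[C@H]1[C@H]1C(=O)C=C[C@H]1C | intermediate
17 | [(1R,2S,3R)-1-hydroxy-2-[(1S,5R)-5-methyl-2-oxocyclopent-3-en-1-yl]-3-[(2Z)-6-methylhepta-2,5-dien-2-yl]cyclopentyl]methyl acetate | CC(=O)OC[C@@]1(O)CC[C@@H](/C(C)=C\CC=C(C)C)[C@H]1[C@H]1C(=O)C=C[C@H]1C | target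

**Step count**
Total: 10 steps. Longest linear sequence: 8 steps (1, 2, 3, 5, 6, 8, 9, 10).

**Three steps most likely to fail**

Step 5. The elimination can also take the C5′ proton (giving the achiral 1-methoxy-3-methyl diene), the methylcyclopentadiene can racemise by 1,5-H shift, and the alcohol may add 1,4 instead of at the ketal carbon. The fallback sets out from 7 and comes back at 10, brominating first and building the ketal afterwards. Treating 7 with LiN(i-Pr)2/Me3SiCl at −78 °C and then NBS gives (4R,5S)-5-bromo-4-methylcyclopent-2-en-1-one F1 (Br anti to CH3). MeOSiMe3/Me3SiOTf converts it into (4S,5R)-4-bromo-3,3-dimethoxy-5-methylcyclopent-1-ene F2. Catalytic Me3SiOTf with 6 at −78 °C then exchanges one methoxy group through the bromo-oxocarbenium ion, the primary OH entering anti to Br, to give 10 without a free methoxy diene.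

Step 6. The C–Br bond may be reduced before the 6-exo closure, or H may reach C3 from the wrong face. The fallback sets out from 10 and comes back at 11, separating ring closure from the C3–H step. A bromine atom-transfer cyclisation without tin hydride (Ir(ppy)3, tris(2-phenylpyridinato)iridium, blue LED, MeCN) gives the C3-bromo ketone F3. Zn in AcOH then forms the zinc enolate, which is protonated from the convex face to give 11.

Step 8. The ketone is hindered, the Z/E ratio may be modest, and the basic ylide can epimerise C3. The fallback sets out from 11 and comes back at 15 by a two-stage Horner–Wittig. Aqueous NaOH converts 13 into (4-methylpent-3-en-1-yl)diphenylphosphine oxide F4. Its lithio derivative (n-BuLi, −78 °C) adds to 11, and the Z-forming β-hydroxy phosphine oxide diastereomer F5 is separated by chromatography. NaH in DMF then effects stereospecific syn-elimination to 15.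

**Further compounds**
F1 | step 5 | (4R,5S)-5-bromo-4-methylcyclopent-2-en-1-one | O=C1C=C[C@@H](C)[C@@H]1Br
F2 | step 5 | (4S,5R)-4-bromo-3,3-dimethoxy-5-methylcyclopent-1-ene | COC1(OC)C=C[C@@H](C)[C@@H]1Br
F3 | step 6 | C3-bromo analogue of 11 (Br on the convex face, acetyl cis to C1′) | O1C[C@@]2(O)CC[C@@](Br)(C(C)=O)[C@H]2[C@H]3[C@]1(OC)C=C[C@H]3C
F4 | step 8 | (4-methylpent-3-en-1-yl)diphenylphosphine oxide | CC(C)=CCCP(=O)(c1ccccc1)c1ccccc1
F5 | step 8 | β-hydroxy phosphine oxide adduct of 11 and F4 (diastereomer giving Z on syn-elimination) | O1C[C@@]2(O)CC[C@@H]([C@@](C)(O)[C@H](CC=C(C)C)P(=O)(c4ccccc4)c4ccccc4)[C@H]2[C@H]3[C@]1(OC)C=C[C@H]3C
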